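**Retrosynthetic overview**
1. Target ⇒ free C-8 alcohol + silyl-protected 2-(hydroxymethyl)acrylic acid (ester last); the 13-acetoxy-7(11)-butenolide ⇒ enol triflate (Stille hydroxymethylation) ⇒ α-keto lactone ⇒ ozonolysis of an α-methylene lactone.
2. 1,10-Epoxide ⇒ peripheral peracid epoxidation of the 1(10)E-olefin of an 8α-silyloxy-parthenolide-type lactone.
3. Ten-membered ring and lactone ⇒ intramolecular Nozaki–Hiyama–Kishi allylation (C6–C7) of an epoxy aldehyde carrying a 2-(bromomethyl)enoate (Baylis–Hillman chemistry on an α-silyloxy aldehyde).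
4. C-8 carbinol ⇒ ketoreductase reduction of a 2-oxo ester, made from ethyl 1,3-dithiane-2-carboxylate and an allylic bromide derived from (2R,3R)-epoxygeraniol (Sharpless epoxidation of geraniol, SeO2 oxidation).
5. Ring order: oxirane C4/C5 → ten-membered carbocycle → γ-lactone → oxirane C1/C10.

Assumption: the target is taken as drawn, which I read as 1R,4R,5R,6S,8S,10R (1β,10α;4α,5β-diepoxide, 6α-lactone oxygen, 8α-ester), and a commercial (S)-selective ketoreductase panel is assumed to contain an enzyme that accepts the 2-oxo ester of step 6. Germacrane numbering is used for the macrocycles.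

**Step 1**
Reactants: 1 geraniol
Product: 2 (2R,3R)-2,3-epoxygeraniol
Conditions: Ti(OiPr)4 (5 mol%), D-(−)-diethyl tartrate (7.5 mol%), t-BuOOH, 4 Å MS, CH2Cl2, −20 °C
Reagents that add atoms: tert-butyl hydroperoxide, CC(C)(C)OO
Why: Katsuki–Sharpless asymmetric epoxidation, in which the Ti–D-tartrate catalyst epoxidises only the allylic-alcohol olefin from the face that gives the (2R,3R)-epoxide (future C-5 and C-4, the first stereocentres), leaving the remote olefin untouched.

**Step 2**
Reactants: 2 (2R,3R)-2,3-epoxygeraniol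
Product: 3 (2R,3R)-epoxygeranyl 4-methoxybenzyl ether
Conditions: NaH, PMBCl, Bu4NI (cat.), THF/DMF, 0 °C → rt
Reagents that add atoms: 4-methoxybenzyl chloride, COc1ccc(CCl)cc1
Why: Williamson etherification of the primary alkoxide, which is benzylated faster than it can undergo Payne rearrangement in an aprotic medium.

**Step 3**
Reactants: 3 (2R,3R)-epoxygeranyl 4-methoxybenzyl ether
Product: 4 (2E)-5-[(2R,3R)-3-{[(4-methoxybenzyl)oxy]methyl}-2-methyloxiran-2-yl]-2-methylpent-2-en-1-ol
Conditions: SeO2 (0.3 equiv), t-BuOOH, CH2Cl2, 0 °C → rt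
Reagents that add atoms: selenium dioxide, O=[Se]=O; tert-butyl hydroperoxide, CC(C)(C)OO (terminal oxidant that regenerates SeO2)
Why: Riley allylic oxidation (ene reaction then [2,3]-shift) is selective for the (E)-methyl group of the terminal trisubstituted olefin and gives the E-allylic alcohol (future C-9).

**Step 4**
Reactants: 4 the E-allylic alcohol
Product: 5 (2R,3R)-2-[(3E)-5-bromo-4-methylpent-3-en-1-yl]-3-{[(4-methoxybenzyl)oxy]methyl}-2-methyloxirane
Conditions: CBr4, PPh3, CH2Cl2, −20 → 0 °C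
Reagents that add atoms: carbon tetrabromide, BrC(Br)(Br)Br
Why: Appel bromination converts the primary allylic alcohol by SN2 under neutral conditions, without epoxide opening or allylic transposition.

**Step 5**
Reactants: 5 the allylic bromide; 6 ethyl 1,3-dithiane-2-carboxylate
Product: 7 ethyl 2-{(2E)-5-[(2R,3R)-3-{[(4-methoxybenzyl)oxy]methyl}-2-methyloxiran-2-yl]-2-methylpent-2-en-1-yl}-1,3-dithiane-2-carboxylate
Conditions: NaH, DMF/toluene, 0 °C → rt
Reagents that add atoms: none
Why: SN2 C-alkylation of the stabilised glyoxylate acyl-anion equivalent with the primary allylic bromide forms the C8–C9 bond.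

**Step 6**
Reactants: 7 the alkylated dithiane
Product: 8 ethyl (4E)-7-[(2R,3R)-3-{[(4-methoxybenzyl)oxy]methyl}-2-methyloxiran-2-yl]-4-methyl-2-oxohept-4-enoate
Conditions: MeI (excess), CaCO3, MeCN/H2O 4:1, 45 °C
Reagents that add atoms: water, O
Why: Alkylative dithioacetal hydrolysis (Fetizon conditions) is neutral and buffered, so the epoxide, the PMB ether and the β,γ-olefin of the new 2-oxo ester survive.

**Step 7**
Reactants: 8 the 2-oxo ester
Product: 9 ethyl (2S,4E)-2-hydroxy-7-[(2R,3R)-3-{[(4-methoxybenzyl)oxy]methyl}-2-methyloxiran-2-yl]-4-methylhept-4-enoate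
Conditions: ketoreductase (S-selective, from a screening panel), NADP+ (cat.), i-PrOH (10% v/v), phosphate buffer pH 7.0/DMSO, 30 °C
Reagents that add atoms: none
Why: Biocatalytic asymmetric carbonyl reduction by a ketoreductase, which delivers hydride from NADPH to one face of the 2-oxo ester and sets C-8 as S under enzyme control, independent of the remote epoxide, at a pH that avoids olefin migration.

**Step 8**
Reactants: 9 the (2S)-hydroxy ester
Product: 10 ethyl (2S,4E)-2-(tert-butyldimethylsilyloxy)-7-[(2R,3R)-3-{[(4-methoxybenzyl)oxy]methyl}-2-methyloxiran-2-yl]-4-methylhept-4-enoate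
Conditions: TBSCl, imidazole, DMF, rt
Reagents that add atoms: tert-butyldimethylsilyl chloride, CC(C)(C)[Si](C)(C)Cl
Why: Standard silylation of the secondary alcohol gives a group that survives every step up to the late fluoride cleavage.

**Step 9**
Reactants: 10 the silyloxy ester
Product: 11 (2S,4E)-2-(tert-butyldimethylsilyloxy)-7-[(2R,3R)-3-{[(4-methoxybenzyl)oxy]methyl}-2-methyloxiran-2-yl]-4-methylhept-4-enal
Conditions: DIBAL-H (1.1 equiv), CH2Cl2, −78 °C; Rochelle salt
Reagents that add atoms: none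
Why: Partial ester reduction stops at the aldehyde because the α-silyloxy ester forms a stable tetrahedral aluminate at −78 °C, and the protected epoxide is not opened at this temperature.

**Step 10**
Reactants: 11 the α-silyloxy aldehyde; 12 methyl acrylate
Product: 13 methyl (4S,6E)-4-(tert-butyldimethylsilyloxy)-3-hydroxy-9-[(2R,3R)-3-{[(4-methoxybenzyl)oxy]methyl}-2-methyloxiran-2-yl]-6-methyl-2-methylidenenon-6-enoate (C-3 epimers)
Conditions: DABCO (1 equiv), methyl acrylate (10 equiv), MeOH (2 equiv), rt, 3–5 d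
Reagents that add atoms: none
Why: Morita–Baylis–Hillman reaction of the activated α-alkoxy aldehyde installs C-11 to C-13, and the new carbinol (C-7) may be a mixture because it becomes sp2 in the next step.

**Step 11**
Reactants: 13 the Baylis–Hillman adduct
Product: 14 methyl (2Z,4S,6E)-2-(bromomethyl)-4-(tert-butyldimethylsilyloxy)-9-[(2R,3R)-3-{[(4-methoxybenzyl)oxy]methyl}-2-methyloxiran-2-yl]-6-methylnona-2,6-dienoate
Conditions: NBS/Me2S (premixed), CH2Cl2, 0 °C → rt
Reagents that add atoms: N-bromosuccinimide, O=C1CCC(=O)N1Br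
Why: Corey–Kim-type activation of the allylic alcohol followed by SN2′ attack of bromide gives the thermodynamically preferred (Z)-2-(bromomethyl)enoate under essentially neutral conditions.

**Step 12**
Reactants: 14 the PMB-protected bromide
Product: 15 methyl (2Z,4S,6E)-2-(bromomethyl)-4-(tert-butyldimethylsilyloxy)-9-[(2R,3R)-3-(hydroxymethyl)-2-methyloxiran-2-yl]-6-methylnona-2,6-dienoate
Conditions: DDQ, CH2Cl2/pH 7 buffer 10:1, 0 °C
Reagents that add atoms: none
Why: Oxidative PMB cleavage by DDQ is orthogonal to the silyl ether, the allylic bromide, the epoxide and the isolated olefin.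

**Step 13**
Reactants: 15 the epoxy alcohol
Product: 16 methyl (2Z,4S,6E)-2-(bromomethyl)-4-(tert-butyldimethylsilyloxy)-9-[(2R,3S)-3-formyl-2-methyloxiran-2-yl]-6-methylnona-2,6-dienoate
Conditions: Dess–Martin periodinane, NaHCO3, CH2Cl2, 0 °C → rt (used crude)
Reagents that add atoms: none
Why: Buffered Dess–Martin oxidation gives the configurationally stable α,β-epoxy aldehyde (no α-hydrogen that can be lost without ring opening) and leaves the allylic bromide alone.

**Step 14**
Reactants: 16 the epoxy aldehyde bromide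
Product: 18 (4R,5R,6S,7S,8S)-8-(tert-butyldimethylsilyloxy)-4,5-epoxygermacra-1(10)E,11(13)-dien-12,6-olide (8α-silyloxyparthenolide; 6α-O; 7α-H), via seco hydroxy ester 17 (not isolated)
Conditions: CrCl2 (10 equiv), degassed THF, rt, syringe-pump addition over 12 h (final 2 mM); aq. NH4Cl; SiO2
Reagents that add atoms: none
Why: Intramolecular Nozaki–Hiyama–Kishi (Barbier-type) 2-(alkoxycarbonyl)allylation closes the ten-membered ring through a crown-shaped chair transition state in which the aldehyde oxygen and the C-8 silyloxy group lie on the periphery and C-7 attacks anti to the epoxide C–O bond, which is expected to give 6S (C-7 is erased in step 16), and the chromium alkoxide then lactonises.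

**Step 15**
Reactants: 18 the epoxy-germacradienolide
Product: 19 (1R,4R,5R,6S,7S,8S,10R)-8-(tert-butyldimethylsilyloxy)-1,10:4,5-diepoxygermacr-11(13)-en-12,6-olide
Conditions: mCPBA (1.2 equiv), NaHCO3, CH2Cl2, 0 °C
Reagents that add atoms: 3-chloroperoxybenzoic acid, O=C(OO)c1cccc(Cl)c1
Why: Prilezhaev epoxidation attacks only the electron-rich 1(10)-olefin, from the peripheral face of the crown conformer as in parthenolide, giving the 1β,10α (1R,10R) epoxide while the electron-poor methylene lactone is inert.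

**Step 16**
Reactants: 19 the diepoxy methylene lactone
Product: 22 (1R,4R,5R,6S,8S,10R)-8-(tert-butyldimethylsilyloxy)-1,10:4,5-diepoxy-11-hydroxy-13-norgermacr-7(11)-en-12,6-olide, via secondary ozonide 20 (not isolated), via 11-keto lactone 21 (not isolated)
Conditions: O3, CH2Cl2, −78 °C (to the end point only), N2 purge; then Me2S, −78 °C → rt
Reagents that add atoms: ozone, [O-][O+]=O
Why: Ozonolysis cleaves the only remaining C=C, and the resulting α-keto-γ-lactone tautomerises to the conjugated enol (as in sotolon), which creates the 7(11)-double bond and erases C-7; excess ozone is purged before the ozonide is reduced so that the enol never meets it.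

**Step 17**
Reactants: 22 the enol
Product: 23 the 11-(trifluoromethanesulfonyloxy) analogue of 22 (enol triflate)
Conditions: PhNTf2, Et3N, DMAP (cat.), CH2Cl2, 0 °C → rt
Reagents that add atoms: N-phenylbis(trifluoromethanesulfonimide), O=S(=O)(N(c1ccccc1)S(=O)(=O)C(F)(F)F)C(F)(F)F
Why: O-Sulfonylation of the acidic enol with a mild triflyl donor gives an electron-poor vinyl triflate without touching the epoxides.

**Step 18**
Reactants: 23 the enol triflate
Product: 24 (1R,4R,5R,6S,8S,10R)-8-(tert-butyldimethylsilyloxy)-1,10:4,5-diepoxy-13-hydroxygermacr-7(11)-en-12,6-olide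
Conditions: Bu3SnCH2OH, Pd2(dba)3 (5 mol%), P(2-furyl)3 (20 mol%), CuI (10 mol%), NMP, 50 °C
Reagents that add atoms: (tributylstannyl)methanol, CCCC[Sn](CCCC)(CCCC)CO
Why: Migita–Kosugi–Stille coupling of the activated α-triflyloxy butenolide transfers the hydroxymethyl group (C-13) under neutral, chloride-free conditions.

**Step 19**
Reactants: 24 the 13-alcohol
Product: 25 (1R,4R,5R,6S,8S,10R)-13-acetoxy-8-(tert-butyldimethylsilyloxy)-1,10:4,5-diepoxygermacr-7(11)-en-12,6-olide
Conditions: Ac2O, pyridine, DMAP (cat.), CH2Cl2, 0 °C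
Reagents that add atoms: acetic anhydride, CC(=O)OC(C)=O
Why: Routine acetylation of the only free (primary allylic) hydroxyl group.

**Step 20**
Reactants: 25 the silyl ether acetate
Product: 26 (1R,4R,5R,6S,8S,10R)-13-acetoxy-1,10:4,5-diepoxy-8-hydroxygermacr-7(11)-en-12,6-olide
Conditions: HF·pyridine, pyridine, THF, 0 °C → rt
Reagents that add atoms: none
Why: Pyridine-buffered fluoride desilylation frees the C-8 alcohol without opening the epoxides or cleaving the acetate, and the weakly acidic medium suppresses 6,12 → 8,12 lactone migration (26 is used at once).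

**Step 21**
Reactants: 27 ethyl 2-(hydroxymethyl)acrylate
Product: 28 ethyl 2-{[(tert-butyldimethylsilyl)oxy]methyl}acrylate
Conditions: TBSCl, imidazole, CH2Cl2, 0 °C → rt
Reagents that add atoms: tert-butyldimethylsilyl chloride, CC(C)(C)[Si](C)(C)Cl
Why: Silylation masks the side-chain hydroxyl so that it cannot compete in the esterification.

**Step 22**
Reactants: 28 the silyloxy ester
Product: 29 2-{[(tert-butyldimethylsilyl)oxy]methyl}acrylic acid
Conditions: LiOH·H2O, THF/H2O 3:1, 0 °C → rt; then 1 M HCl to pH 4, 0 °C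
Reagents that add atoms: lithium hydroxide, [Li+].[OH-]
Why: Saponification of the unhindered ethyl ester under cold, mild conditions that the primary silyl ether tolerates.

**Step 23**
Reactants: 26 the C-8 alcohol; 29 the silyl-protected acid
Product: 30 (1R,4R,5R,6S,8S,10R)-13-acetoxy-8-[(2-{[(tert-butyldimethylsilyl)oxy]methyl}acryloyl)oxy]-1,10:4,5-diepoxygermacr-7(11)-en-12,6-olide
Conditions: DIC, DMAP (0.2 equiv), CH2Cl2, 0 °C → rt
Reagents that add atoms: none
Why: Steglich esterification acylates the C-8 oxygen, so the C-8 configuration is retained.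

**Step 24**
Reactants: 30 the silyl-protected ester
Product: 31 the target, (1R,4R,5R,6S,8S,10R)-13-acetoxy-1,10:4,5-diepoxy-8-{[2-(hydroxymethyl)acryloyl]oxy}germacr-7(11)-en-12,6-olide
Conditions: HF·pyridine, pyridine, THF, 0 °C
Reagents that add atoms: none
Why: Buffered fluoride cleavage of the primary silyl ether is fast and leaves the acetate, the acrylate, the butenolide and both epoxides intact.

**Compound list**
1 | geraniol | CC(C)=CCC/C(C)=C/CO | starting material
2 | (2R,3R)-2,3-epoxygeraniol | CC(C)=CCC[C@@]1(C)O[C@@H]1CO | intermediate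
3 | (2R,3R)-epoxygeranyl 4-methoxybenzyl ether | CC(C)=CCC[C@@]1(C)O[C@@H]1COCc1ccc(OC)cc1 | intermediate
4 | E-allylic alcohol (C-9 hydroxyl) | OC/C(C)=C/CC[C@@]1(C)O[C@@H]1COCc1ccc(OC)cc1 | intermediate
5 | E-allylic bromide | BrC/C(C)=C/CC[C@@]1(C)O[C@@H]1COCc1ccc(OC)cc1 | intermediate
6 | ethyl 1,3-dithiane-2-carboxylate | CCOC(=O)C1SCCCS1 | starting material
7 | 2-alkylated ethyl 1,3-dithiane-2-carboxylate | CCOC(=O)C1(C/C(C)=C/CC[C@@]2(C)O[C@@H]2COCc2ccc(OC)cc2)SCCCS1 | intermediate
8 | 2-oxo ester | CCOC(=O)C(=O)C/C(C)=C/CC[C@@]1(C)O[C@@H]1COCc1ccc(OC)cc1 | intermediate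
9 | (2S)-2-hydroxy ester | CCOC(=O)[C@@H](O)C/C(C)=C/CC[C@@]1(C)O[C@@H]1COCc1ccc(OC)cc1 | intermediate
10 | (2S)-2-silyloxy ester | CCOC(=O)[C@@H](O[Si](C)(C)C(C)(C)C)C/C(C)=C/CC[C@@]1(C)O[C@@H]1COCc1ccc(OC)cc1 | intermediate
11 | (2S)-2-silyloxy aldehyde | O=C[C@@H](O[Si](C)(C)C(C)(C)C)C/C(C)=C/CC[C@@]1(C)O[C@@H]1COCc1ccc(OC)cc1 | intermediate
12 | methyl acrylate | C=CC(=O)OC | starting material
13 | Baylis–Hillman adduct (C-7 carbinol epimers, 8S) | C=C(C(=O)OC)C(O)[C@@H](O[Si](C)(C)C(C)(C)C)C/C(C)=C/CC[C@@]1(C)O[C@@H]1COCc1ccc(OC)cc1 | intermediate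
14 | (Z)-2-(bromomethyl)enoate PMB ether | COC(=O)/C(CBr)=C/[C@@H](O[Si](C)(C)C(C)(C)C)C/C(C)=C/CC[C@@]1(C)O[C@@H]1COCc1ccc(OC)cc1 | intermediate
15 | epoxy alcohol bromide | COC(=O)/C(CBr)=C/[C@@H](O[Si](C)(C)C(C)(C)C)C/C(C)=C/CC[C@@]1(C)O[C@@H]1CO | intermediate
16 | epoxy aldehyde bromide | COC(=O)/C(CBr)=C/[C@@H](O[Si](C)(C)C(C)(C)C)C/C(C)=C/CC[C@@]1(C)O[C@@H]1C=O | intermediate
17 | seco hydroxy ester: methyl (4R,5R,6S,7S,8S)-8-silyloxy-4,5-epoxy-6-hydroxygermacra-1(10)E,11(13)-dien-12-oate | CC(C)(C)[Si](C)(C)O[C@H]1C/C(C)=C/CC[C@@]2(C)O[C@@H]2[C@@H](O)[C@@H]1C(=C)C(=O)OC | intermediate (not isolated)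
18 | 8α-(tert-butyldimethylsilyloxy)parthenolide | CC(C)(C)[Si](C)(C)O[C@H]1C/C(C)=C/CC[C@@]2(C)O[C@@H]2[C@H]2OC(=O)C(=C)[C@H]12 | intermediate
19 | 1β,10α;4α,5β-diepoxy methylene lactone | CC(C)(C)[Si](C)(C)O[C@H]1C[C@@]2(C)O[C@@H]2CC[C@@]2(C)O[C@@H]2[C@H]2OC(=O)C(=C)[C@H]12 | intermediate
20 | secondary ozonide of 19 (spiro-1,2,4-trioxolane at C-11, C-11 undefined) | CC(C)(C)[Si](C)(C)O[C@H]1C[C@@]2(C)O[C@@H]2CC[C@@]2(C)O[C@@H]2[C@H]2OC(=O)C3(OCOO3)[C@H]12 | intermediate (not isolated)
21 | 11-keto lactone (13-nor, 7α-H) | CC(C)(C)[Si](C)(C)O[C@H]1C[C@@]2(C)O[C@@H]2CC[C@@]2(C)O[C@@H]2[C@H]2OC(=O)C(=O)[C@H]12 | intermediate (not isolated)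
22 | 11-hydroxy-7(11)-ene lactone (enol) | CC(C)(C)[Si](C)(C)O[C@H]1C[C@@]2(C)O[C@@H]2CC[C@@]2(C)O[C@@H]2[C@H]2OC(=O)C(O)=C12 | intermediate
23 | enol triflate | CC(C)(C)[Si](C)(C)O[C@H]1C[C@@]2(C)O[C@@H]2CC[C@@]2(C)O[C@@H]2[C@H]2OC(=O)C(OS(=O)(=O)C(F)(F)F)=C12 | intermediate
24 | 13-hydroxy butenolide | CC(C)(C)[Si](C)(C)O[C@H]1C[C@@]2(C)O[C@@H]2CC[C@@]2(C)O[C@@H]2[C@H]2OC(=O)C(CO)=C12 | intermediate
25 | 13-acetoxy butenolide silyl ether | CC(C)(C)[Si](C)(C)O[C@H]1C[C@@]2(C)O[C@@H]2CC[C@@]2(C)O[C@@H]2[C@H]2OC(=O)C(COC(C)=O)=C12 | intermediate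
26 | 13-acetoxy-8α-hydroxy butenolide | O[C@H]1C[C@@]2(C)O[C@@H]2CC[C@@]2(C)O[C@@H]2[C@H]2OC(=O)C(COC(C)=O)=C12 | intermediate
27 | ethyl 2-(hydroxymethyl)acrylate | C=C(CO)C(=O)OCC | starting material
28 | ethyl 2-{[(tert-butyldimethylsilyl)oxy]methyl}acrylate | C=C(CO[Si](C)(C)C(C)(C)C)C(=O)OCC | intermediate
29 | 2-{[(tert-butyldimethylsilyl)oxy]methyl}acrylic acid | C=C(CO[Si](C)(C)C(C)(C)C)C(=O)O | intermediate
30 | silyl-protected target | C=C(CO[Si](C)(C)C(C)(C)C)C(=O)O[C@H]1C[C@@]2(C)O[C@@H]2CC[C@@]2(C)O[C@@H]2[C@H]2OC(=O)C(COC(C)=O)=C12 | intermediate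
31 | CNP0282791.1 | C=C(CO)C(=O)O[C@H]1C[C@@]2(C)O[C@@H]2CC[C@@]2(C)O[C@@H]2[C@H]2OC(=O)C(COC(C)=O)=C12 | target

**Step count and risks**
Total steps: 24. Longest linear sequence: 22 (steps 1–20, 23, 24).

Risky step: step 7 (the panel may hold no ketoreductase that accepts the bulky, lipophilic keto ester). Fallback, from 8 back to 9, replacing asymmetric reduction by kinetic resolution: NaBH4 (0.3 equiv, EtOH, −40 °C) reduces 8 to the C-2 epimeric hydroxy esters F1. A lipase (Burkholderia cepacia lipase, vinyl acetate, MTBE) acetylates only the (2S)-epimer to the (2S)-acetate F2, which is separated from the unreacted (2R)-epimer of F1 (recycled to 8 with Dess–Martin periodinane). K2CO3/EtOH at 0 °C removes the acetyl group and gives 9.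

Risky step: step 14 (macrocyclisation). Intramolecular allylchromium closure of E,E-germacranolide rings is an established tactic, but the configuration at C-6 rests on macrocyclic control working against the Felkin preference of the epoxy aldehyde. Fallback, from 16 back to 18: if cyclisation of 16 gives the C-6 epimer, the (6R)-lactone F3, the centre is corrected instead of re-optimising the cyclisation. LiOH (THF/H2O, 0 °C) opens F3 to the (6R)-hydroxy acid F4. Mitsunobu lactonisation (PPh3, DIAD, THF, high dilution, 0 °C) then recloses the lactone by SN2 displacement with inversion at C-6 and returns 18.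

Risky step: step 18 (Stille transfer of an sp3 hydroxymethyl group onto a crowded, epoxide-bearing triflate). Fallback, from 19 back to 25, bypassing steps 16–19: OsO4 (cat.)/NMO in acetone/H2O dihydroxylates the exocyclic methylene of 19 to the 11,13-diol F5 (C-11 epimers, immaterial). A lipase (Candida antarctica lipase B, vinyl acetate, MTBE) acetylates only the primary hydroxyl to give the 13-acetoxy-11-hydroxy lactone F6. SOCl2/pyridine at 0 °C dehydrates the tertiary alcohol into conjugation to give 25.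

**Further compounds**
F1 | step 7 | ethyl (2RS,4E)-2-hydroxy-7-[(2R,3R)-3-{[(4-methoxybenzyl)oxy]methyl}-2-methyloxiran-2-yl]-4-methylhept-4-enoate (C-2 epimers) | CCOC(=O)C(O)C/C(C)=C/CC[C@@]1(C)O[C@@H]1COCc1ccc(OC)cc1
F2 | step 7 | (2S)-2-acetoxy ester (acetate of 9) | CCOC(=O)[C@@H](OC(C)=O)C/C(C)=C/CC[C@@]1(C)O[C@@H]1COCc1ccc(OC)cc1
F3 | step 14 | (6R)-epimer of lactone 18 (cis-fused, 6β-O) | CC(C)(C)[Si](C)(C)O[C@H]1C/C(C)=C/CC[C@@]2(C)O[C@@H]2[C@@H]2OC(=O)C(=C)[C@H]12
F4 | step 14 | (6R)-6-hydroxy-8α-silyloxy-4,5-epoxygermacra-1(10)E,11(13)-dien-12-oic acid | CC(C)(C)[Si](C)(C)O[C@H]1C/C(C)=C/CC[C@@]2(C)O[C@@H]2[C@H](O)[C@@H]1C(=C)C(=O)O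
F5 | step 18 | 11,13-dihydroxy-11,13-dihydro derivative of 19 (C-11 epimers) | CC(C)(C)[Si](C)(C)O[C@H]1C[C@@]2(C)O[C@@H]2CC[C@@]2(C)O[C@@H]2[C@H]2OC(=O)C(O)(CO)[C@H]12
F6 | step 18 | 13-acetoxy-11-hydroxy-11,13-dihydro derivative of 19 (C-11 epimers) | CC(C)(C)[Si](C)(C)O[C@H]1C[C@@]2(C)O[C@@H]2CC[C@@]2(C)O[C@@H]2[C@H]2OC(=O)C(O)(COC(C)=O)[C@H]12
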